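**Retrosynthetic overview**
1. The strategy rests on one carbon: the inner ester carbonyl that ties C1 of ring B (flanked by the 2-oxygen and the 6-methyl group) to O4 of ring C. It is disconnected to a ring A–ring B aryl bromide, carbon monoxide and the ring C phenol.
2. The outer ring A–ring B ester is cut conventionally to 2,3,4-trimethoxy-6-methylbenzoic acid (from 3,4,5-trimethoxytoluene by bromination and lithiation/carboxylation) and 4-bromo-3-(methoxymethoxy)-5-methylphenol.
3. That phenol comes from 2-bromo-3-methylphenol by methoxymethyl protection and sterically directed C–H borylation/oxidation at C5; ring C is orsellinic acid carried as its benzyl ester.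
4. No ring is formed, all three benzene rings are bought; the order is ring A–ring B ester, then ring B–ring C ester by carbonylation, then acetal cleavage and hydrogenolysis.

Key step: step 7

Remark: the target has no stereocentre; ring A is the trimethoxytoluoyl unit, ring B the inner orsellinate and ring C the terminal orsellinic acid.

**Route**

Step 1
Reactants: 1 3,4,5-trimethoxytoluene
Product: 2 2-bromo-3,4,5-trimethoxytoluene
Conditions: NBS (1.0 equiv), MeCN, 0 °C to rt
Reagents that add atoms: N-bromosuccinimide O=C1CCC(=O)N1Br
Why: Electrophilic aromatic bromination; the two free ring positions of 1 are equivalent and strongly activated, so one equivalent of NBS should give a single monobromide.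

Step 2
Reactants: 2 2-bromo-3,4,5-trimethoxytoluene
Product: 4 2,3,4-trimethoxy-6-methylbenzoic acid, via aryllithium 3 (not isolated)
Conditions: n-BuLi, THF, −78 °C; CO2 (dry gas), −78 °C to rt; aq. HCl work-up
Reagents that add atoms: carbon dioxide O=C=O
Why: Bromine–lithium exchange at −78 °C outruns benzylic deprotonation, and carboxylation of the aryllithium with CO2 should deliver the doubly ortho-substituted benzoic acid.

Step 3
Reactants: 5 2-bromo-3-methylphenol
Product: 6 2-bromo-1-(methoxymethoxy)-3-methylbenzene
Conditions: MOMCl, i-Pr2NEt, CH2Cl2, 0 °C to rt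
Reagents that add atoms: chloromethyl methyl ether COCCl
Why: O-alkylation of the phenol with the reactive α-chloro ether (Williamson-type etherification) gives an acetal that is inert to the iridium catalysis, the bases and the palladium catalysis that follow.

Step 4
Reactants: 6 2-bromo-1-(methoxymethoxy)-3-methylbenzene
Product: 8 4-bromo-3-(methoxymethoxy)-5-methylphenol, via aryl pinacol boronate 7 (not isolated)
Conditions: [Ir(OMe)(cod)]2 (1.5 mol%), 4,4'-di-tert-butyl-2,2'-bipyridine (3 mol%), B2pin2 (1.0 equiv), THF, 80 °C; evaporate; then THF, aq. NaOH, 30% H2O2, 0 °C to rt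
Reagents that add atoms: hydrogen peroxide OO
Why: Sterically governed iridium-catalysed C–H borylation should go to C5, the only ring C–H without an ortho substituent, while the aryl bromide is tolerated, and one-pot oxidation of the C–B bond with basic peroxide (1,2-aryl shift from boron to oxygen) should give the phenol without touching the acetal.

Step 5
Reactants: 4 2,3,4-trimethoxy-6-methylbenzoic acid, 8 4-bromo-3-(methoxymethoxy)-5-methylphenol
Product: 10 4-bromo-3-(methoxymethoxy)-5-methylphenyl 2,3,4-trimethoxy-6-methylbenzoate, via acid chloride 9 (not isolated)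
Conditions: 4, (COCl)2, DMF (cat.), CH2Cl2, 0 °C to rt, evaporate; then 8, Et3N, DMAP (cat.), CH2Cl2, 0 °C to rt
Reagents that add atoms: none
Why: Acid chloride formation followed by DMAP-catalysed O-acylation (nucleophilic catalysis through the acylpyridinium ion) should join the hindered acid to the unhindered phenol under basic conditions that keep the acetal intact.

Step 6
Reactants: 11 orsellinic acid (2,4-dihydroxy-6-methylbenzoic acid)
Product: 12 benzyl 2,4-dihydroxy-6-methylbenzoate
Conditions: BnBr (1.05 equiv), KHCO3, DMF, rt
Reagents that add atoms: benzyl bromide BrCc1ccccc1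
Why: Chemoselective SN2 alkylation of the carboxylate, since KHCO3 deprotonates only the carboxylic acid and leaves both phenols protonated and unalkylated.

Step 7
Reactants: 10 4-bromo-3-(methoxymethoxy)-5-methylphenyl 2,3,4-trimethoxy-6-methylbenzoate, 12 benzyl 2,4-dihydroxy-6-methylbenzoate, 13 carbon monoxide
Product: 14 benzyl 2-hydroxy-4-{[2-(methoxymethoxy)-6-methyl-4-[(2,3,4-trimethoxy-6-methylbenzoyl)oxy]benzoyl]oxy}-6-methylbenzoate
Conditions: Pd(OAc)2 (5 mol%), Xantphos (6 mol%), CO (1 atm), 12 (1.2 equiv), Et3N (3 equiv), toluene, 100 °C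
Reagents that add atoms: none
Why: Zerovalent palladium, formed in situ from Pd(OAc)2 and Xantphos under CO, inserts into the C–Br bond of 10, CO inserts into the aryl–palladium bond to give an aroyl divalent palladium complex, and the 4-phenoxide of 12 displaces bromide so that C–O reductive elimination releases the ester and returns zerovalent palladium. The closest known reaction type is the palladium-catalysed aryloxycarbonylation of aryl bromides with phenols at atmospheric CO pressure using wide-bite-angle bisphosphines. No ring is closed and no stereocentre is formed. The step needs site selectivity between the two hydroxyls of 12: the 4-hydroxyl is para to the ester, more acidic and free, whereas the 2-hydroxyl is held in a hydrogen bond to the benzyl ester carbonyl and should stay unacylated. It also needs the existing ring A ester to survive phenoxide at 100 °C, which its two ortho substituents (methyl and methoxy) should secure by shielding the carbonyl from transesterification. The two ortho groups on ring B slow oxidative addition, which is why the temperature is raised and the CO pressure kept low, while the large bite angle of Xantphos keeps the hindered acyl complex productive.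

Step 8
Reactants: 14 benzyl 2-hydroxy-4-{[2-(methoxymethoxy)-6-methyl-4-[(2,3,4-trimethoxy-6-methylbenzoyl)oxy]benzoyl]oxy}-6-methylbenzoate
Product: 15 benzyl 2-hydroxy-4-{[2-hydroxy-6-methyl-4-[(2,3,4-trimethoxy-6-methylbenzoyl)oxy]benzoyl]oxy}-6-methylbenzoate
Conditions: TFA/CH2Cl2 (1:9), 0 °C to rt; aq. NaHCO3 work-up
Reagents that add atoms: none
Why: Acid-catalysed acetal cleavage through the oxocarbenium ion should free the ring B phenol, which is then stabilised by a hydrogen bond to the neighbouring ester carbonyl, while aryl and benzyl esters are inert to dilute TFA at this temperature.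

Step 9
Reactants: 15 benzyl 2-hydroxy-4-{[2-hydroxy-6-methyl-4-[(2,3,4-trimethoxy-6-methylbenzoyl)oxy]benzoyl]oxy}-6-methylbenzoate
Product: 16 2-hydroxy-4-{[2-hydroxy-6-methyl-4-[(2,3,4-trimethoxy-6-methylbenzoyl)oxy]benzoyl]oxy}-6-methylbenzoic acid (CNP0332884.0)
Conditions: H2 (1 atm), Pd/C (10%), EtOAc, rt
Reagents that add atoms: none
Why: Catalytic hydrogenolysis of the benzylic C–O bond should release the carboxylic acid under neutral conditions at room temperature, which leaves both aryl esters intact and avoids decarboxylation of the orsellinic acid terminus.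

**Compound list**
1 | 3,4,5-trimethoxytoluene | COc1cc(C)cc(OC)c1OC | starting material
2 | 2-bromo-3,4,5-trimethoxytoluene | COc1cc(C)c(Br)c(OC)c1OC | intermediate
3 | (2,3,4-trimethoxy-6-methylphenyl)lithium (not isolated) | COc1cc(C)c([Li])c(OC)c1OC | intermediate
4 | 2,3,4-trimethoxy-6-methylbenzoic acid | COc1cc(C)c(C(=O)O)c(OC)c1OC | intermediate
5 | 2-bromo-3-methylphenol | Cc1cccc(O)c1Br | starting material
6 | 2-bromo-1-(methoxymethoxy)-3-methylbenzene | Cc1cccc(OCOC)c1Br | intermediate
7 | 2-[4-bromo-3-(methoxymethoxy)-5-methylphenyl]-4,4,5,5-tetramethyl-1,3,2-dioxaborolane (not isolated) | Cc1cc(B2OC(C)(C)C(C)(C)O2)cc(OCOC)c1Br | intermediate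
8 | 4-bromo-3-(methoxymethoxy)-5-methylphenol | Cc1cc(O)cc(OCOC)c1Br | intermediate
9 | 2,3,4-trimethoxy-6-methylbenzoyl chloride (not isolated) | COc1cc(C)c(C(=O)Cl)c(OC)c1OC | intermediate
10 | 4-bromo-3-(methoxymethoxy)-5-methylphenyl 2,3,4-trimethoxy-6-methylbenzoate | COc1cc(C)c(C(=O)Oc2cc(C)c(Br)c(OCOC)c2)c(OC)c1OC | intermediate
11 | orsellinic acid (2,4-dihydroxy-6-methylbenzoic acid) | Cc1cc(O)cc(O)c1C(=O)O | starting material
12 | benzyl 2,4-dihydroxy-6-methylbenzoate | Cc1cc(O)cc(O)c1C(=O)OCc1ccccc1 | intermediate
13 | carbon monoxide | [C-]#[O+] | starting material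
14 | benzyl 2-hydroxy-4-{[2-(methoxymethoxy)-6-methyl-4-[(2,3,4-trimethoxy-6-methylbenzoyl)oxy]benzoyl]oxy}-6-methylbenzoate | COc1cc(C)c(C(=O)Oc2cc(C)c(C(=O)Oc3cc(C)c(C(=O)OCc4ccccc4)c(O)c3)c(OCOC)c2)c(OC)c1OC | intermediate
15 | benzyl 2-hydroxy-4-{[2-hydroxy-6-methyl-4-[(2,3,4-trimethoxy-6-methylbenzoyl)oxy]benzoyl]oxy}-6-methylbenzoate | COc1cc(C)c(C(=O)Oc2cc(C)c(C(=O)Oc3cc(C)c(C(=O)OCc4ccccc4)c(O)c3)c(O)c2)c(OC)c1OC | intermediate
16 | 2-hydroxy-4-{[2-hydroxy-6-methyl-4-[(2,3,4-trimethoxy-6-methylbenzoyl)oxy]benzoyl]oxy}-6-methylbenzoic acid | COc1cc(C)c(C(=O)Oc2cc(C)c(C(=O)Oc3cc(C)c(C(=O)O)c(O)c3)c(O)c2)c(OC)c1OC | target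

**Step count**
Total steps: 9. Longest linear sequence: 6 steps (steps 3, 4, 5, 7, 8, 9; the ring A branch through steps 1, 2, 5, 7, 8, 9 is equally long).

**Steps most likely to fail**

1. Step 7. Oxidative addition into the doubly ortho-substituted, electron-rich C–Br bond may be too slow under CO, so that the catalyst aggregates to palladium metal. The hindered acyl palladium complex may also be reduced or hydrolysed before the weakly nucleophilic phenoxide captures it. The fallback gives up the carbonylation and uses a classical depside acylation, in which ring B already carries its carboxyl carbon. It sets out from orsellinic acid 11 and acid chloride 9 (made from acid 4 as in step 5) and comes back to the route at 14. Alkylation of 11 with allyl bromide and KHCO3 in DMF should give allyl 2,4-dihydroxy-6-methylbenzoate F1. Acylation of its unchelated 4-hydroxyl with 9 (Et3N, DMAP, CH2Cl2) should give allyl 2-hydroxy-6-methyl-4-[(2,3,4-trimethoxy-6-methylbenzoyl)oxy]benzoate F2. MOMCl and i-Pr2NEt in refluxing CH2Cl2 should cap the chelated 2-hydroxyl to give allyl 2-(methoxymethoxy)-6-methyl-4-[(2,3,4-trimethoxy-6-methylbenzoyl)oxy]benzoate F3. Pd(PPh3)4 with N-methylaniline in THF should remove the allyl group to give 2-(methoxymethoxy)-6-methyl-4-[(2,3,4-trimethoxy-6-methylbenzoyl)oxy]benzoic acid F4. Esterification of F4 with the 4-hydroxyl of benzyl ester 12 (EDC·HCl, DMAP, CH2Cl2) then gives 14.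

2. Step 4. Turnover of the iridium catalyst may stall on this bromide- and acetal-bearing arene, some borylation may occur next to the small methoxymethoxy group to give an isomer that is hard to separate, and material may be lost in the peroxide stage. The fallback takes both ring B oxygens from orcinol instead of introducing one by C–H functionalisation. It sets out from acid chloride 9 (from acid 4) together with commercial orcinol (5-methylbenzene-1,3-diol) and comes back to the route at 10. Monobromination of orcinol with NBS (1 equiv, MeCN, 0 °C), para to one hydroxyl, should give 4-bromo-5-methylbenzene-1,3-diol F5. One equivalent of 9 with Et3N at low temperature should acylate the hydroxyl remote from bromine, the other being flanked by bromine and less nucleophilic, to give 4-bromo-3-hydroxy-5-methylphenyl 2,3,4-trimethoxy-6-methylbenzoate F6. MOMCl and i-Pr2NEt then cap the remaining hydroxyl and give 10.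

3. Step 8. Acetal cleavage at the position next to the ester may be slow enough for the acid to attack the two aryl ester links or the benzyl ester, and the released formaldehyde equivalent may alkylate the electron-rich rings. The fallback moves the acid treatment to a robust early stage and exchanges the acetal for a benzyl ether, so that the end of the synthesis is a single neutral hydrogenolysis. It sets out from bromide 10 and comes back to the route at the target 16. TFA in CH2Cl2 should cleave the acetal of 10 to give 4-bromo-3-hydroxy-5-methylphenyl 2,3,4-trimethoxy-6-methylbenzoate F6, the same bromophenol as in the fallback for step 4. BnBr and K2CO3 in DMF should give 3-(benzyloxy)-4-bromo-5-methylphenyl 2,3,4-trimethoxy-6-methylbenzoate F7. The carbonylative coupling of step 7 with 12 and 13 (Pd(OAc)2, Xantphos, Et3N, toluene, 100 °C) should give benzyl 4-{[2-(benzyloxy)-6-methyl-4-[(2,3,4-trimethoxy-6-methylbenzoyl)oxy]benzoyl]oxy}-2-hydroxy-6-methylbenzoate F8. Hydrogenolysis over Pd/C in EtOAc removes both benzyl groups and gives 16.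

**Further compounds**
F1 | step 7 | allyl 2,4-dihydroxy-6-methylbenzoate | Cc1cc(O)cc(O)c1C(=O)OCC=C
F2 | step 7 | allyl 2-hydroxy-6-methyl-4-[(2,3,4-trimethoxy-6-methylbenzoyl)oxy]benzoate | COc1cc(C)c(C(=O)Oc2cc(C)c(C(=O)OCC=C)c(O)c2)c(OC)c1OC
F3 | step 7 | allyl 2-(methoxymethoxy)-6-methyl-4-[(2,3,4-trimethoxy-6-methylbenzoyl)oxy]benzoate | COc1cc(C)c(C(=O)Oc2cc(C)c(C(=O)OCC=C)c(OCOC)c2)c(OC)c1OC
F4 | step 7 | 2-(methoxymethoxy)-6-methyl-4-[(2,3,4-trimethoxy-6-methylbenzoyl)oxy]benzoic acid | COc1cc(C)c(C(=O)Oc2cc(C)c(C(=O)O)c(OCOC)c2)c(OC)c1OC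
F5 | step 4 | 4-bromo-5-methylbenzene-1,3-diol | Cc1cc(O)cc(O)c1Br
F6 | step 4 | 4-bromo-3-hydroxy-5-methylphenyl 2,3,4-trimethoxy-6-methylbenzoate | COc1cc(C)c(C(=O)Oc2cc(C)c(Br)c(O)c2)c(OC)c1OC
F7 | step 8 | 3-(benzyloxy)-4-bromo-5-methylphenyl 2,3,4-trimethoxy-6-methylbenzoate | COc1cc(C)c(C(=O)Oc2cc(C)c(Br)c(OCc3ccccc3)c2)c(OC)c1OC
F8 | step 8 | benzyl 4-{[2-(benzyloxy)-6-methyl-4-[(2,3,4-trimethoxy-6-methylbenzoyl)oxy]benzoyl]oxy}-2-hydroxy-6-methylbenzoate | COc1cc(C)c(C(=O)Oc2cc(C)c(C(=O)Oc3cc(C)c(C(=O)OCc4ccccc4)c(O)c3)c(OCc5ccccc5)c2)c(OC)c1OC
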